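**Retrosynthetic overview**
1. Feature: in the ten-membered carbocycle C1–C10, the methine C4 (CHMe) lies between the furanone enol-ether carbon C3 and the C5 methylene. It is read as the reduced form of a C4=C5 ring alkene conjugated with the 3(2H)-furanone ring (O, C3, C2, C1, C10).
2. Last events: the C8 tiglate (acylation) and C4–H/C5–H (face-selective hydrogenation). Before them, C4=C5 is made by ring-closing metathesis of a C3-isopropenyl furanone that carries a C6-vinyl trans-γ-lactone.
3. The furanone comes from a C10-hydroxy ynone (C1 aldehyde plus 2-methylbut-1-en-3-yne, oxidation, 5-endo-dig closure). The γ-lactone comes from C6–OH and the C12 ester.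
4. The all-syn C6/C7/C8 triad is built by an Evans syn aldol at C7–C8 (methylsuccinate imide plus citramalate aldehyde), followed by a C6 vinyl ketone and its chelation-controlled reduction. C10 and C11 come from the chiral pool.
5. Ring order: γ-lactone, then furanone, then the ten-membered carbocycle.

Key step: step 17

Remark: germacranolide numbering is used throughout (C1 ketone, C2, C3, C4, C5, C6 lactone carbinol, C7, C8 ester carbinol, C9, C10 quaternary, C11/C12 lactone CHMe and C=O), compound 5 is taken as a catalogue compound, and C8–O carries a benzyl ether because step 11 needs a chelating oxygen and step 12 an acid-stable group.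

Step 1
Reactants: 1 (R)-citramalic acid
Product: 2 (2R)-2-methylbutane-1,2,4-triol
Conditions: BH3·SMe2, B(OMe)3, THF, 0 °C → rt; MeOH quench, evaporation
Reagents that add atoms: none
Why: Borane reduction of carboxylic acids takes both carboxyl groups to primary alcohols and leaves untouched the tertiary carbinol carbon (the future C10, R, from the chiral pool).

Step 2
Reactants: 2 (2R)-2-methylbutane-1,2,4-triol
Product: 3 2-[(4R)-2,2,4-trimethyl-1,3-dioxolan-4-yl]ethanol
Conditions: 2,2-dimethoxypropane, pTsOH·H2O (cat.), acetone, rt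
Reagents that add atoms: 2,2-dimethoxypropane, COC(C)(C)OC
Why: Acid-catalysed transacetalisation under equilibrium control prefers the five-membered dioxolane across the C10 and C1 oxygens to the six- or seven-membered alternatives, so only the primary C8 hydroxyl stays free.

Step 3
Reactants: 3 2-[(4R)-2,2,4-trimethyl-1,3-dioxolan-4-yl]ethanol
Product: 4 2-[(4R)-2,2,4-trimethyl-1,3-dioxolan-4-yl]acetaldehyde
Conditions: IBX, EtOAc, 80 °C; filtration
Reagents that add atoms: none
Why: IBX oxidation of a primary alcohol stops at the aldehyde and is worked up by filtration, which suits a small, water-soluble β-alkoxy aldehyde with no stereocentre next to the carbonyl group.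

Step 4
Reactants: 5 (2S)-4-methoxy-2-methyl-4-oxobutanoic acid
Product: 6 1-tert-butyl 4-methyl (2S)-2-methylbutanedioate
Conditions: tert-butyl 2,2,2-trichloroacetimidate, BF3·OEt2 (cat.), CH2Cl2–cyclohexane, rt
Reagents that add atoms: tert-butyl 2,2,2-trichloroacetimidate, CC(C)(C)OC(=N)C(Cl)(Cl)Cl
Why: Acid-catalysed tert-butylation of a carboxylic acid with the trichloroacetimidate runs without base, so the purchased C11 stereocentre (S) and the methyl ester are not touched.

Step 5
Reactants: 6 1-tert-butyl 4-methyl (2S)-2-methylbutanedioate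
Product: 7 (3S)-4-tert-butoxy-3-methyl-4-oxobutanoic acid
Conditions: LiOH·H2O (1.1 equiv), THF–H2O, 0 °C; then 1 M HCl to pH 3
Reagents that add atoms: lithium hydroxide, [Li+].[OH-]
Why: Chemoselective saponification: hydroxide attacks the unhindered methyl ester by acyl–oxygen cleavage while the tert-butyl ester is inert, and at 0 °C the C11–H next to that ester is not exchanged.

Step 6
Reactants: 7 (3S)-4-tert-butoxy-3-methyl-4-oxobutanoic acid; 8 (4R)-4-benzyl-1,3-oxazolidin-2-one
Product: 10 tert-butyl (2S)-4-[(4R)-4-benzyl-2-oxo-1,3-oxazolidin-3-yl]-2-methyl-4-oxobutanoate, via mixed pivalic anhydride 9 (not isolated)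
Conditions: PivCl, Et3N, THF, −20 °C; then LiCl, 8, −20 °C → rt
Reagents that add atoms: pivaloyl chloride, CC(C)(C)C(=O)Cl (its atoms stay only in 9)
Why: N-Acylation of an Evans oxazolidinone by the mixed-anhydride method: the auxiliary attacks 9 at the less hindered succinyl carbonyl and not at the pivaloyl one.

Step 7
Reactants: 10 tert-butyl (2S)-4-[(4R)-4-benzyl-2-oxo-1,3-oxazolidin-3-yl]-2-methyl-4-oxobutanoate; 4 2-[(4R)-2,2,4-trimethyl-1,3-dioxolan-4-yl]acetaldehyde
Product: 13 syn-aldol imide (7R,8S,10R,11S) bearing a free C8 hydroxyl, via Z-boron enolate 11 (not isolated), via boron aldolate 12 (not isolated)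
Conditions: Bu2BOTf, Et3N, CH2Cl2, −78 → 0 °C; 4, −78 → 0 °C; pH 7 buffer, MeOH, 30 % H2O2, 0 °C
Reagents that add atoms: dibutylboron triflate, CCCCB(CCCC)OS(=O)(=O)C(F)(F)F (its atoms stay only in 11 and 12)
Why: Evans syn-aldol reaction: soft enolisation gives the Z boron enolate 11, which adds to 4 through a Zimmerman–Traxler chair on the face away from the benzyl group of the (R)-auxiliary, so C7 (R) and C8 (S) are set syn under reagent control, and the bulky tert-butyl ester keeps the new C8 oxygen from closing onto C12.

Step 8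
Reactants: 13 syn-aldol imide
Product: 14 tert-butyl (2S,3R,4S)-4-hydroxy-3-[methoxy(methyl)carbamoyl]-2-methyl-5-[(4R)-2,2,4-trimethyl-1,3-dioxolan-4-yl]pentanoate
Conditions: MeONHMe·HCl, AlMe3, CH2Cl2, −20 → 0 °C; aq. potassium sodium tartrate
Reagents that add atoms: N,O-dimethylhydroxylamine hydrochloride, CNOC.Cl
Why: Weinreb transamidation with the aluminium amide, helped by the free C8 hydroxyl that binds aluminium next to the imide, cleaves the exocyclic acyl–nitrogen bond and frees the auxiliary without epimerising C7.

Step 9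
Reactants: 14 β-hydroxy Weinreb amide
Product: 15 tert-butyl (2S,3R,4S)-4-(benzyloxy)-3-[methoxy(methyl)carbamoyl]-2-methyl-5-[(4R)-2,2,4-trimethyl-1,3-dioxolan-4-yl]pentanoate
Conditions: benzyl 2,2,2-trichloroacetimidate, TfOH (5 mol %), CH2Cl2–cyclohexane, 0 °C
Reagents that add atoms: benzyl 2,2,2-trichloroacetimidate, N=C(OCc1ccccc1)C(Cl)(Cl)Cl
Why: Acid-catalysed O-benzylation with the trichloroacetimidate avoids the basic conditions that would trigger retro-aldol cleavage, and it gives an ether that can chelate in step 11, survives the acid of step 12 and is inert to gold and ruthenium.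

Step 10
Reactants: 15 benzyloxy Weinreb amide; 16 vinylmagnesium bromide
Product: 17 tert-butyl (2S,3R)-3-{(1S)-1-(benzyloxy)-2-[(4R)-2,2,4-trimethyl-1,3-dioxolan-4-yl]ethyl}-2-methyl-4-oxohex-5-enoate
Conditions: THF, −78 → 0 °C; poured into cold 1 M HCl
Reagents that add atoms: none
Why: The Weinreb ketone synthesis stops at the ketone stage, so one vinyl group (C5 plus the carbon later lost as ethene) is delivered to C6, the tert-butyl ester is spared, and the cold acidic quench protonates the released amine before it can add to the enone.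

Step 11
Reactants: 17 C6 vinyl ketone
Product: 18 tert-butyl (2S,3S,4R)-3-{(1S)-1-(benzyloxy)-2-[(4R)-2,2,4-trimethyl-1,3-dioxolan-4-yl]ethyl}-4-hydroxy-2-methylhex-5-enoate
Conditions: Zn(BH4)2, Et2O, −78 → −30 °C; aq. NH4Cl
Reagents that add atoms: none
Why: Chelation-controlled 1,2-reduction of a β-alkoxy ketone: zinc bridges the C6 carbonyl and the C8 benzyloxy oxygen in a six-membered chelate with C9 equatorial and the C11 branch axial, and hydride enters axially anti to that branch, so 1,3-syn and 1,2-syn induction reinforce each other and set C6 (R), completing the all-syn triad.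

Step 12
Reactants: 18 allylic alcohol
Product: 20 (3S,4R,5R)-4-[(1S,3R)-1-(benzyloxy)-3,4-dihydroxy-3-methylbutyl]-3-methyl-5-vinyloxolan-2-one, via trihydroxy acid 19 (not isolated)
Conditions: TFA–CH2Cl2–H2O (5:10:1), 0 °C → rt; aq. NaHCO3
Reagents that add atoms: none
Why: Acidolysis and lactonisation: TFA removes the tert-butyl group as isobutene and hydrolyses the acetonide, and in 19 only the C6 hydroxyl can reach C12 through a five-membered ring because C8–O is benzylated, which gives the 6,7-trans γ-lactone with its three ring substituents all trans and no stereocentre disturbed.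

Step 13
Reactants: 20 lactone diol
Product: 21 (2R,4S)-4-(benzyloxy)-2-hydroxy-2-methyl-4-[(2R,3R,4S)-4-methyl-5-oxo-2-vinyloxolan-3-yl]butanal
Conditions: IBX, DMSO, rt
Reagents that add atoms: none
Why: IBX oxidises the primary C1 alcohol of the 1,2-diol to the α-hydroxy aldehyde without glycol cleavage and cannot touch the tertiary C10 hydroxyl.

Step 14
Reactants: 21 α-hydroxy aldehyde; 22 2-methylbut-1-en-3-yne
Product: 24 C1 propargylic diol (6R,7R,8S,10R,11S; C1 epimers), via lithium acetylide 23 (not isolated)
Conditions: 22, n-BuLi, THF, −78 °C; then 21 (one third of an equivalent), −78 °C; AcOH quench at −78 °C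
Reagents that add atoms: n-butyllithium, [Li]CCCC (lithium stays only in 23)
Why: 1,2-Addition of a lithium acetylide to an aldehyde: at −78 °C the aldehyde reacts far faster than the γ-lactone, one extra equivalent covers the C10 hydroxyl, and the new C1 carbinol forms as an epimer mixture that is erased in step 15.

Step 15
Reactants: 24 C1 propargylic diol
Product: 25 C10-hydroxy ynone (6R,7R,8S,10R,11S)
Conditions: IBX, DMSO, rt
Reagents that add atoms: none
Why: IBX oxidation of the propargylic alcohol gives the ynone, again without cleaving the bond to the adjacent tertiary carbinol, and removes the C1 stereocentre.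

Step 16
Reactants: 25 C10-hydroxy ynone
Product: 26 (3S,4R,5R)-4-{(1S)-1-(benzyloxy)-2-[(2R)-2-methyl-3-oxo-5-(prop-1-en-2-yl)-2,3-dihydrofuran-2-yl]ethyl}-3-methyl-5-vinyloxolan-2-one
Conditions: (Ph3P)AuCl (5 mol %), AgOTf (5 mol %), toluene, rt
Reagents that add atoms: none
Why: Gold-catalysed 5-endo-dig cycloisomerisation of an α'-hydroxy ynone: the carbophilic cation activates the alkyne, the C10 hydroxyl adds to C3 and protodeauration gives the 3(2H)-furanone with C10 unchanged.

Step 17
Reactants: 26 isopropenyl furanone with C6-vinyl lactone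
Product: 27 (4Z,6R,7R,8S,10R,11S)-8-(benzyloxy)-3,10-epoxy-1-oxogermacra-2,4-dien-12,6-olide
Conditions: second-generation Grubbs catalyst RuCl2(=CHPh)(PCy3)(H2IMes) (15 mol % in portions), 1,4-benzoquinone (30 mol %), toluene (1 mM), 100 °C, argon sparge
Reagents that add atoms: none
Why: Olefin metathesis by the Chauvin mechanism: the ruthenium benzylidene first exchanges with the unhindered, monosubstituted C6 vinyl group, and the C5 alkylidene so formed adds across the 1,1-disubstituted isopropenyl bond through a ruthenacyclobutane whose cycloreversion gives C4=C5 and Ru=CH2, ethene being swept out as the driving force. The closest known reaction type is ring-closing metathesis to trisubstituted nine- and ten-membered cycloalkenes, which is known to depend strongly on the substrate. The one ring closed is the ten-membered carbocycle C1–C10 (nine-membered if counted through the furanone oxygen), formed by end-to-end union of two terminal alkenes that sit on the two preformed five-membered rings. No stereocentre is created, and the ring-cis (Z) geometry should be enforced because the short C6–C9 chain cannot span a ring-trans C4=C5 bond next to the planar furanone. The step needs cyclisation to beat oligomerisation, which is served by high dilution and by the fact that only the C7–C8, C8–C9 and C9–C10 bonds rotate freely between the rigid furanone and the trans-lactone. The lactone ring holds its carbonyl away from C5, so it cannot tie up the alkylidene as a chelate, and benzoquinone suppresses isomerisation of the vinyl group by ruthenium hydrides.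

Step 18
Reactants: 27 4,5-dehydro macrocycle
Product: 28 (4S,6R,7R,8S,10R,11S)-8-(benzyloxy)-3,10-epoxy-1-oxogermacr-2-en-12,6-olide
Conditions: H2 (1 atm), Rh/Al2O3 (5 wt % Rh), EtOAc, rt
Reagents that add atoms: none
Why: Heterogeneous syn-hydrogenation: the inner face of the ring-cis C4=C5 bond is covered by the C7–C9 chain and the oxygen bridge, so both hydrogens should arrive from the outer face, which puts H on the β face of C4 and the methyl group α (4S), and Rh/Al2O3 is chosen because it should neither hydrogenolyse the allylic C6–O bond or the benzyl ether nor migrate the double bond as palladium can.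

Step 19
Reactants: 28 4,5-dihydro benzyl ether
Product: 29 (4S,6R,7R,8S,10R,11S)-3,10-epoxy-8-hydroxy-1-oxogermacr-2-en-12,6-olide
Conditions: H2 (1 atm), Pd(OH)2/C, EtOAc–EtOH, rt
Reagents that add atoms: none
Why: Hydrogenolysis of a benzyl ether: C6–O is no longer allylic, so the lactone is safe, and the hindered vinylogous-ester C2=C3 bond should resist reduction at 1 atm.

Step 20
Reactants: 29 C8 alcohol; 30 tigloyl chloride
Product: 31 target, (4S,6R,7S,8S,10R,11S)-3,10-epoxy-1-oxo-8-(tigloyloxy)germacr-2-en-12,6-olide
Conditions: DMAP, pyridine, CH2Cl2, 0 °C → rt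
Reagents that add atoms: none
Why: DMAP-catalysed acylation of the only free hydroxyl with retention at C8; pyridine is too weak a base to form the vinylketene or to enolise C4 or C11, so the E geometry of the tiglate and all stereocentres are kept.

**Compound list**
1 | (R)-citramalic acid | OC(=O)C[C@@](C(=O)O)(C)O | starting material
2 | (2R)-2-methylbutane-1,2,4-triol | OCC[C@@](CO)(C)O | intermediate
3 | 2-[(4R)-2,2,4-trimethyl-1,3-dioxolan-4-yl]ethanol | OCC[C@]1(C)COC(C)(C)O1 | intermediate
4 | 2-[(4R)-2,2,4-trimethyl-1,3-dioxolan-4-yl]acetaldehyde | O=CC[C@]1(C)COC(C)(C)O1 | intermediate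
5 | (2S)-4-methoxy-2-methyl-4-oxobutanoic acid | OC(=O)[C@@H](C)CC(=O)OC | starting material
6 | 1-tert-butyl 4-methyl (2S)-2-methylbutanedioate | CC(C)(C)OC(=O)[C@@H](C)CC(=O)OC | intermediate
7 | (3S)-4-tert-butoxy-3-methyl-4-oxobutanoic acid | CC(C)(C)OC(=O)[C@@H](C)CC(=O)O | intermediate
8 | (4R)-4-benzyl-1,3-oxazolidin-2-one | O=C1N[C@H](Cc2ccccc2)CO1 | starting material
9 | mixed pivalic anhydride of 7 | CC(C)(C)OC(=O)[C@@H](C)CC(=O)OC(=O)C(C)(C)C | intermediate
10 | tert-butyl (2S)-4-[(4R)-4-benzyl-2-oxo-1,3-oxazolidin-3-yl]-2-methyl-4-oxobutanoate | CC(C)(C)OC(=O)[C@@H](C)CC(=O)N1[C@H](Cc2ccccc2)COC1=O | intermediate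
11 | (Z)-dibutylboron enolate of 10 | CCCCB(CCCC)O/C(=C\[C@H](C)C(=O)OC(C)(C)C)N1[C@H](Cc2ccccc2)COC1=O | intermediate
12 | dibutylboron aldolate of 13 | CC(C)(C)OC(=O)[C@@H](C)[C@H]([C@@H](OB(CCCC)CCCC)C[C@]1(C)COC(C)(C)O1)C(=O)N1[C@H](Cc2ccccc2)COC1=O | intermediate
13 | tert-butyl (2S,3R,4S)-3-{[(4R)-4-benzyl-2-oxo-1,3-oxazolidin-3-yl]carbonyl}-4-hydroxy-2-methyl-5-[(4R)-2,2,4-trimethyl-1,3-dioxolan-4-yl]pentanoate | CC(C)(C)OC(=O)[C@@H](C)[C@H]([C@@H](O)C[C@]1(C)COC(C)(C)O1)C(=O)N1[C@H](Cc2ccccc2)COC1=O | intermediate
14 | β-hydroxy Weinreb amide (name in step 8) | CC(C)(C)OC(=O)[C@@H](C)[C@H]([C@@H](O)C[C@]1(C)COC(C)(C)O1)C(=O)N(C)OC | intermediate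
15 | benzyloxy Weinreb amide (name in step 9) | CC(C)(C)OC(=O)[C@@H](C)[C@H]([C@@H](OCc1ccccc1)C[C@]1(C)COC(C)(C)O1)C(=O)N(C)OC | intermediate
16 | vinylmagnesium bromide | C=C[Mg]Br | starting material
17 | C6 vinyl ketone (name in step 10) | CC(C)(C)OC(=O)[C@@H](C)[C@H]([C@@H](OCc1ccccc1)C[C@]1(C)COC(C)(C)O1)C(=O)C=C | intermediate
18 | all-syn C6 allylic alcohol (name in step 11) | CC(C)(C)OC(=O)[C@@H](C)[C@H]([C@@H](OCc1ccccc1)C[C@]1(C)COC(C)(C)O1)[C@H](O)C=C | intermediate
19 | trihydroxy acid: free C12 acid with C6, C10 and C1 hydroxyls and C8 benzyl ether | OC(=O)[C@@H](C)[C@H]([C@@H](OCc1ccccc1)C[C@@](C)(O)CO)[C@H](O)C=C | intermediate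
20 | lactone diol (name in step 12) | c1ccccc1CO[C@@H](C[C@@](C)(O)CO)[C@H]1[C@H](C)C(=O)O[C@@H]1C=C | intermediate
21 | α-hydroxy aldehyde (name in step 13) | c1ccccc1CO[C@@H](C[C@@](C)(O)C=O)[C@H]1[C@H](C)C(=O)O[C@@H]1C=C | intermediate
22 | 2-methylbut-1-en-3-yne | C=C(C)C#C | starting material
23 | lithium 3-methylbut-3-en-1-yn-1-ide | [Li]C#CC(C)=C | intermediate
24 | propargylic diol, both C1 epimers, C10–OH free | c1ccccc1CO[C@@H](C[C@@](C)(O)C(O)C#CC(C)=C)[C@H]1[C@H](C)C(=O)O[C@@H]1C=C | intermediate
25 | C10-hydroxy ynone (C1 ketone, C2≡C3, isopropenyl on C3) | c1ccccc1CO[C@@H](C[C@@](C)(O)C(=O)C#CC(C)=C)[C@H]1[C@H](C)C(=O)O[C@@H]1C=C | intermediate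
26 | isopropenyl furanone with C6-vinyl lactone (name in step 16) | c1ccccc1CO[C@@H](C[C@@]1(C)OC(=CC1=O)C(C)=C)[C@H]1[C@H](C)C(=O)O[C@@H]1C=C | intermediate
27 | 4,5-dehydro macrocycle, ring-cis alkene (name in step 17) | c1ccccc1CO[C@H]1C[C@@]2(C)OC(=CC2=O)/C(C)=C\[C@H]2OC(=O)[C@@H](C)[C@H]12 | intermediate
28 | 4,5-dihydro macrocycle, benzyl ether (name in step 18) | c1ccccc1CO[C@H]1C[C@@]2(C)OC(=CC2=O)[C@@H](C)C[C@H]2OC(=O)[C@@H](C)[C@H]12 | intermediate
29 | C8 alcohol (name in step 19) | O[C@H]1C[C@@]2(C)OC(=CC2=O)[C@@H](C)C[C@H]2OC(=O)[C@@H](C)[C@H]12 | intermediate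
30 | tigloyl chloride, (E)-2-methylbut-2-enoyl chloride | C/C=C(\C)C(=O)Cl | starting material
31 | CNP0235937.1 (name in step 20) | C/C=C(\C)C(=O)O[C@H]1C[C@@]2(C)OC(=CC2=O)[C@@H](C)C[C@H]2OC(=O)[C@@H](C)[C@H]12 | target

**Step count**
Total step count: 20.
Longest linear sequence: 17 steps (1 → 31 through steps 1–3 and 7–20). Steps 4–6 form the side branch.

**Steps most likely to fail**

Step 17 (ring closure). The C5 alkylidene may react with a second molecule faster than with the electron-poor, 1,1-disubstituted isopropenyl group, because the ring being built is strained. The catalyst may also decay, or isomerise the vinyl group, at the temperature needed.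
- The fallback is a relay version of the same closure. It sets out from 21 and rejoins the route at 27.
- Commercial (E)-3-methylpent-2-en-4-yn-1-ol is O-allylated (NaH, allyl bromide) to the relay enyne F1.
- The lithium acetylide of F1 adds to 21 to give the diol F2, IBX gives the ynone F3, and the gold-catalysed closure gives the relay furanone F4.
- With the same ruthenium catalyst the carbene loads on the unhindered allyl ether and expels 2,5-dihydrofuran. This places it directly on C4 as a disubstituted alkylidene, which then only has to find the reactive C6 vinyl group to give 27.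

Step 18 (C4). Hydrogen may be delivered to both faces if the ring exposes its inner face. The double bond may also migrate on the metal, or the allylic C6–O bond may be hydrogenolysed.
- The fallback sets out from 27 and rejoins at 28. It replaces surface hydrogenation by 1,6-conjugate reduction with [(Ph3P)CuH]6 (toluene, a few equivalents of H2O, rt).
- Hydride goes to C5 and gives the extended copper enolate F5, so C4 is set by protonation and not by hydrogen delivery.
- Because C4–H is the vinylogous α-position of the furanone, the C4 epimer F6, should it form, can be equilibrated with DBU, separated and recycled toward 28.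

Step 11 (C6). Chelation control may erode through an open transition state, or 1,4-reduction of the vinyl ketone may compete.
- The fallback moves from substrate control to catalyst control. It sets out from 15 and rejoins at 18.
- Lithium trimethylsilylacetylide converts 15 into the silyl ynone F7.
- Transfer hydrogenation with RuCl[(S,S)-TsDPEN](p-cymene) in 2-propanol sets C6 in the propargylic alcohol F8.
- K2CO3 in MeOH gives the terminal alkyne F9.
- Semihydrogenation (H2, Pd/CaCO3 poisoned with Pb(OAc)2, quinoline) gives 18.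

**Further compounds**
F1 | step 17 | (E)-3-methyl-5-(prop-2-en-1-yloxy)pent-3-en-1-yne | C#C/C(C)=C/COCC=C
F2 | step 17 | relay propargylic diol (C1 epimers) | c1ccccc1CO[C@@H](C[C@@](C)(O)C(O)C#C/C(C)=C/COCC=C)[C@H]1[C@H](C)C(=O)O[C@@H]1C=C
F3 | step 17 | relay C10-hydroxy ynone | c1ccccc1CO[C@@H](C[C@@](C)(O)C(=O)C#C/C(C)=C/COCC=C)[C@H]1[C@H](C)C(=O)O[C@@H]1C=C
F4 | step 17 | relay furanone with allyloxymethyl-capped C4 alkene and C6-vinyl lactone | c1ccccc1CO[C@@H](C[C@@]1(C)OC(=CC1=O)/C(C)=C/COCC=C)[C@H]1[C@H](C)C(=O)O[C@@H]1C=C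
F5 | step 18 | extended copper enolate (C1–O–Cu, C1=C2, C3=C4) | c1ccccc1CO[C@H]1C[C@@]2(C)OC(C=C2O[Cu])=C(C)C[C@H]2OC(=O)[C@@H](C)[C@H]12
F6 | step 18 | C4 epimer (4R) of 28 | c1ccccc1CO[C@H]1C[C@@]2(C)OC(=CC2=O)[C@H](C)C[C@H]2OC(=O)[C@@H](C)[C@H]12
F7 | step 11 | C6 trimethylsilylethynyl ketone | CC(C)(C)OC(=O)[C@@H](C)[C@H]([C@@H](OCc1ccccc1)C[C@]1(C)COC(C)(C)O1)C(=O)C#C[Si](C)(C)C
F8 | step 11 | (6S)-propargylic alcohol, silylated | CC(C)(C)OC(=O)[C@@H](C)[C@H]([C@@H](OCc1ccccc1)C[C@]1(C)COC(C)(C)O1)[C@H](O)C#C[Si](C)(C)C
F9 | step 11 | (6S)-propargylic alcohol, terminal alkyne | CC(C)(C)OC(=O)[C@@H](C)[C@H]([C@@H](OCc1ccccc1)C[C@]1(C)COC(C)(C)O1)[C@H](O)C#C
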